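**Plan**

- Retrosynthesis: the C8–O aroyl bond is cut first, taking the 4-hydroxybenzoate off a germacra-1(10),5-diene-4,8-diol. C5 and C10 are then rejoined across the ten-membered ring, and the resulting decalin is simplified through C4–C15, C7–isopropyl and C8–O back to Wieland–Miescher ketone.
- Enabling feature: in the ring C1–C10 the two E alkenes C1=C10 and C5=C6 are 1,6-related, so C5 and C10 face each other. A C5–C10 bond turns the macrocycle into a trans-decalin (ring A = C1–C5 + C10, ring B = C5–C10). Its equatorial C1 leaving group and equatorial C6 boron are both antiperiplanar to the shared bond, and C4, C7 and C8 sit on rigid chairs.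
- Forward order: rings A and B are bought together. Ring B receives the C8 oxygen and the C7 isopropyl group, and ring A the C4 carbinol and the C1 mesylate. The ten-membered ring appears only when C5–C10 is broken; desilylation, acylation at O8 and release of the phenol finish the route.
- Stereochemistry: the quaternary C10 of the (R)-ketone is the only bought stereocentre, and its axial methyl steers C1, C8, C5, C4 and finally C6/C7 by substrate control. C1, C5, C6 and C10 are then spent on the two E alkenes, while C4 (R), C7 (S) and C8 (S) are carried into the target.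

Key step: step 13

Remark on the chemistry: germacrane/eudesmane numbering is used for every compound (angular methyl on C10, C15 on C4); β is the face of the decalin that carries the C10 methyl and α the opposite face.

Step 1
Reactants: 1 (R)-(−)-Wieland–Miescher ketone
Product: 2 1β-hydroxy-10β-methyloctal-5-en-7-one
Conditions: NaBH4 (0.27 equiv), EtOH, −10 → 0 °C; then H2O
Reagents that add atoms: none
Why: Chemoselective borohydride 1,2-reduction, in which the isolated C1 ketone is much more electrophilic than the conjugated C7 carbonyl and hydride arrives axially on the α face away from the angular methyl, so the new C1 carbinol should carry an equatorial β-hydroxyl cis to that methyl.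

Step 2
Reactants: 2 1β-hydroxy-10β-methyloctal-5-en-7-one
Product: 3 1β-pivaloyloxy-10β-methyloctal-5-en-7-one
Conditions: PivCl (2 equiv), pyridine, DMAP (0.2 equiv), CH2Cl2, 0 → 40 °C
Reagents that add atoms: pivaloyl chloride, CC(C)(C)C(=O)Cl
Why: DMAP-catalysed acylation of the only hydroxyl gives an ester without α-hydrogens that is too hindered to be attacked by the amide base, the Grignard reagent or the boranes used later, and no stereocentre is touched.

Step 3
Reactants: 3 1β-pivaloyloxy-10β-methyloctal-5-en-7-one
Product: 6 8α-hydroxy-1β-pivaloyloxy-10β-methyloctal-5-en-7-one, via TMS dienol ether 4 (not isolated), via 8α-trimethylsilyloxy enone 5 (not isolated)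
Conditions: LDA (1.2 equiv), THF, −78 °C, then TMSCl, −78 → 0 °C; solvent exchange; mCPBA (1.1 equiv), hexane–CH2Cl2, −20 → 0 °C; 1 M aq HCl, THF, 0 °C
Reagents that add atoms: mCPBA, O=C(OO)c1cccc(Cl)c1
Why: Rubottom oxidation, in which kinetic α′-deprotonation at C8 gives the cross-conjugated 2-silyloxydiene, its electron-rich C7=C8 bond is epoxidised on the α face opposite the axial C10 methyl (1,3 to C8), and silyl migration followed by hydrolysis leaves the equatorial 8α-hydroxyl, which is also the more stable epimer of this epimerisable centre.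

Step 4
Reactants: 6 8α-hydroxy-1β-pivaloyloxy-10β-methyloctal-5-en-7-one
Product: 7 8α-(tert-butyldimethylsilyloxy)-1β-pivaloyloxy-10β-methyloctal-5-en-7-one
Conditions: TBSCl (1.5 equiv), imidazole (3 equiv), DMF, rt
Reagents that add atoms: tert-butyldimethylsilyl chloride, CC(C)(C)[Si](C)(C)Cl
Why: Imidazole-promoted silylation of an unhindered secondary α-ketol installs a group orthogonal to the pivalate without silylating the enone, and C8 keeps its equatorial α configuration.

Step 5
Reactants: 7 8α-(tert-butyldimethylsilyloxy)-1β-pivaloyloxy-10β-methyloctal-5-en-7-one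
Product: 8 8α-(tert-butyldimethylsilyloxy)-1β-pivaloyloxy-10β-methylhexalin-4,6-dien-7-yl triflate
Conditions: Tf2O (1.3 equiv), 2,6-di-tert-butyl-4-methylpyridine (1.6 equiv), CH2Cl2, 0 °C → rt
Reagents that add atoms: triflic anhydride, O=S(=O)(OS(=O)(=O)C(F)(F)F)C(F)(F)F
Why: Enone-to-dienyl-triflate conversion of the kind routine for steroidal 4-en-3-ones, in which O-triflylation gives a triflyloxyallyl cation and the hindered, non-nucleophilic pyridine removes the γ-proton at C4 to give the more stable linearly conjugated heteroannular diene while C8–H stays in place.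

Step 6
Reactants: 8 8α-(tert-butyldimethylsilyloxy)-1β-pivaloyloxy-10β-methylhexalin-4,6-dien-7-yl triflate; 9 isopropylmagnesium chloride
Product: 10 8α-(tert-butyldimethylsilyloxy)-1β-pivaloyloxy-15-noreudesma-4,6-diene
Conditions: 9 (1.6 equiv, 2 M in THF), Fe(acac)3 (10 mol %), THF–NMP, −30 → 0 °C
Reagents that add atoms: isopropylmagnesium chloride (9), CC(C)[Mg]Cl
Why: Iron-catalysed Kumada-type alkenyl–alkyl cross-coupling, in which the low-valent iron species formed from the trivalent iron precatalyst turns over at low temperature faster than β-hydride elimination or ester attack, so a secondary alkyl Grignard reagent should couple with the alkenyl triflate without isomerisation and with pivalate, silyl ether and C8 intact.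

Step 7
Reactants: 10 8α-(tert-butyldimethylsilyloxy)-1β-pivaloyloxy-15-noreudesma-4,6-diene
Product: 12 8α-(tert-butyldimethylsilyloxy)-1β-pivaloyloxy-15-noreudesm-6-en-4α-ol (5αH), via 4α-alkylborane 11 (not isolated)
Conditions: BH3·THF (1.05 equiv), THF, −10 °C → rt; then 3 M aq NaOH, 30% H2O2, 0 °C
Reagents that add atoms: hydrogen peroxide, OO
Why: Brown hydroboration–oxidation of a conjugated diene, in which boron bonds to the open diene terminus C4 (charge build-up at C5 is allyl-stabilised) while C6=C7 is screened by the isopropyl group and the neighbouring silyl ether, and syn addition from the α face opposite the angular methyl sets 4α-O and 5α-H and thus the trans ring fusion, the oxidation proceeding with retention.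

Step 8
Reactants: 12 8α-(tert-butyldimethylsilyloxy)-1β-pivaloyloxy-15-noreudesm-6-en-4α-ol
Product: 13 8α-(tert-butyldimethylsilyloxy)-1β-pivaloyloxy-15-noreudesm-6-en-4-one (5αH, trans-fused)
Conditions: Dess–Martin periodinane (1.3 equiv), pyridine (3 equiv), CH2Cl2, 0 °C → rt
Reagents that add atoms: none
Why: Dess–Martin oxidation under pyridine buffering is essentially neutral, so the secondary carbinol becomes the ketone without enolisation, the doubly activated C5–H keeps its α configuration and C6=C7 stays out of conjugation.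

Step 9
Reactants: 13 8α-(tert-butyldimethylsilyloxy)-1β-pivaloyloxy-15-noreudesm-6-en-4-one
Product: 14 8α-(tert-butyldimethylsilyloxy)-1β-pivaloyloxyeudesma-4(15),6-diene (5αH)
Conditions: Zn, CH2Br2, TiCl4, THF, −40 → 5 °C (reagent aged); then 13, CH2Cl2, 0 °C → rt
Reagents that add atoms: dibromomethane, BrCBr
Why: Lombardo–Takai methylenation, whose gem-dimetallic zinc/titanium reagent is nucleophilic but practically non-basic and ignores esters, so the epimerisable β,γ-unsaturated ketone should be methylenated with C5 unchanged where a phosphorus ylide could enolise it.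

Step 10
Reactants: 14 8α-(tert-butyldimethylsilyloxy)-1β-pivaloyloxyeudesma-4(15),6-diene
Product: 16 8α-(tert-butyldimethylsilyloxy)-1β-pivaloyloxyeudesm-6-en-4α-ol (4β-methyl), via 4α-hydroperoxide 15 (not isolated)
Conditions: Co(acac)2 (20 mol %), PhSiH3 (2.5 equiv), O2 (1 atm), THF, 0 °C → rt; then PPh3 (1.2 equiv)
Reagents that add atoms: dioxygen, O=O
Why: Mukaiyama hydration (Markovnikov hydrogen-atom transfer from a cobalt hydride made from the divalent cobalt salt), in which the hydrogen atom goes to the exposed CH2 terminus faster than to the crowded trisubstituted C6=C7 bond and the tertiary C4 radical takes up O2 along the equatorial α trajectory because the axial β approach meets the C10 methyl, giving 4α-OH/4β-CH3, the epimer that methyl-metal addition to 13 would not deliver.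

Step 11
Reactants: 16 8α-(tert-butyldimethylsilyloxy)-1β-pivaloyloxyeudesm-6-en-4α-ol
Product: 17 8α-(tert-butyldimethylsilyloxy)eudesm-6-ene-1β,4α-diol
Conditions: i-Bu2AlH (4 equiv), CH2Cl2, −78 → −20 °C; aq potassium sodium tartrate
Reagents that add atoms: none
Why: Reductive ester cleavage with an aluminium hydride removes the hindered pivalate under non-hydrolytic conditions that leave silyl ether, alkene, tertiary alcohol and all stereocentres untouched.

Step 12
Reactants: 17 8α-(tert-butyldimethylsilyloxy)eudesm-6-ene-1β,4α-diol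
Product: 18 8α-(tert-butyldimethylsilyloxy)-4α-hydroxyeudesm-6-en-1β-yl methanesulfonate
Conditions: MsCl (1.5 equiv), pyridine, 0 °C → rt
Reagents that add atoms: methanesulfonyl chloride, CS(=O)(=O)Cl
Why: Chemoselective sulfonylation, in which the secondary equatorial C1 hydroxyl reacts in pyridine while the tertiary C4 hydroxyl does not, C–O at C1 is retained, and the leaving group is introduced only now that no enolisable C4 ketone or strong base remains ahead of it.

Step 13
Reactants: 18 8α-(tert-butyldimethylsilyloxy)-4α-hydroxyeudesm-6-en-1β-yl methanesulfonate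
Product: 21 (1(10)E,5E,4R,7S,8S)-8-(tert-butyldimethylsilyloxy)germacra-1(10),5-dien-4-ol, via oxaborolane 19 (not isolated), via sodium borate 20 (not isolated)
Conditions: BH3·THF (4 equiv), THF, 0 °C → rt; H2O (dropwise, 0 °C); 3 M aq NaOH, rt → 40 °C
Reagents that add atoms: none
Why: Borane first converts the C4 hydroxyl into an alkoxyborane and adds syn across C6=C7 from the α face, placing boron equatorial on C6 and hydrogen axial on C7 and settling as oxaborolane 19; hydroxide then gives the tetracoordinate borate 20, whose C6–B pair becomes the C5=C6 π bond while the C5–C10 σ bond breaks, its pair becomes the C1=C10 π bond and mesylate leaves C1. This is the boron-electrofuge, extended variant of the Grob fragmentation (hydroboration followed by boronate 1,4-fragmentation of decalin-1-yl sulfonates), a known entry to (E,E)-cyclodeca-1,6-dienes. No carbocycle is closed: the ten-membered ring is released by scission of the bond shared by rings A and B, and the five-membered B–O tether of 19 and 20 is transient and hydrolysed. The only lasting new stereocentre, C7, is fixed by the α-face syn addition, which is enforced by the axial methyl groups on C10 and C4, both syn-axial to the β position of C6, and which leaves the isopropyl group equatorial (7S). Because the equatorial C6–B and C1–OMs bonds are each antiperiplanar to C5–C10 in the locked chair–chair trans-decalin, C4 ends trans to C7 and C2 trans to C9, so both alkenes should be E. The step needs boron on C6 rather than C7, which the fully substituted C7 flanked by the C8 silyl ether secures, and it needs free borane destroyed by water before base is added so that the liberated diene is not hydroborated, while the neopentyl equatorial mesylate resists substitution and elimination in the meantime.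

Step 14
Reactants: 21 (1(10)E,5E,4R,7S,8S)-8-(tert-butyldimethylsilyloxy)germacra-1(10),5-dien-4-ol
Product: 22 (1(10)E,5E,4R,7S,8S)-germacra-1(10),5-diene-4,8-diol
Conditions: Bu4NF (3 equiv), THF, rt → 45 °C
Reagents that add atoms: none
Why: Fluoride-mediated desilylation cleaves only the Si–O bond under non-acidic conditions, which avoids proton-induced transannular cyclisation of the 1,6-diene and leaves C8 unchanged.

Step 15
Reactants: 22 (1(10)E,5E,4R,7S,8S)-germacra-1(10),5-diene-4,8-diol; 23 4-acetoxybenzoyl chloride
Product: 24 (1(10)E,5E,4R,7S,8S)-4-hydroxygermacra-1(10),5-dien-8-yl 4-acetoxybenzoate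
Conditions: 23 (1.3 equiv), pyridine, DMAP (0.2 equiv), CH2Cl2, 0 °C → rt
Reagents that add atoms: 4-acetoxybenzoyl chloride (23), CC(=O)Oc1ccc(C(=O)Cl)cc1
Why: DMAP-catalysed acylation discriminates the secondary C8 hydroxyl from the tertiary allylic C4 hydroxyl, the excess pyridine keeps the medium basic for the acid-sensitive diene, and the C8–O bond is not broken.

Step 16
Reactants: 24 (1(10)E,5E,4R,7S,8S)-4-hydroxygermacra-1(10),5-dien-8-yl 4-acetoxybenzoate
Product: 25 (1(10)E,5E,4R,7S,8S)-4-hydroxygermacra-1(10),5-dien-8-yl 4-hydroxybenzoate (CNP0277965.1)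
Conditions: NH3 (2 M in MeOH), 0 °C; evaporation
Reagents that add atoms: none
Why: Chemoselective aminolysis, in which the activated aryl acetate is cleaved far faster than the hindered secondary alkyl benzoate (further deactivated once the phenol is free), and work-up by evaporation exposes the diene to no acid.

**Compound list**

1 | (R)-(−)-Wieland–Miescher ketone (C1 and C7 ketones, C5=C6, 10β-methyl) | C[C@]12C(=O)CCCC1=CC(=O)CC2 | starting material
2 | 1β-hydroxy-10β-methyloctal-5-en-7-one | C[C@]12[C@H](O)CCCC1=CC(=O)CC2 | intermediate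
3 | 1β-pivaloyloxy-10β-methyloctal-5-en-7-one | C[C@]12[C@H](OC(=O)C(C)(C)C)CCCC1=CC(=O)CC2 | intermediate
4 | 1β-pivaloyloxy-7-trimethylsilyloxy-10β-methylhexalin-5,7-diene (not isolated) | C[C@]12[C@H](OC(=O)C(C)(C)C)CCCC1=CC(O[Si](C)(C)C)=CC2 | intermediate
5 | 8α-trimethylsilyloxy-1β-pivaloyloxy-10β-methyloctal-5-en-7-one (not isolated) | C[C@]12[C@H](OC(=O)C(C)(C)C)CCCC1=CC(=O)[C@@H](O[Si](C)(C)C)C2 | intermediate
6 | 8α-hydroxy-1β-pivaloyloxy-10β-methyloctal-5-en-7-one | C[C@]12[C@H](OC(=O)C(C)(C)C)CCCC1=CC(=O)[C@@H](O)C2 | intermediate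
7 | 8α-(tert-butyldimethylsilyloxy)-1β-pivaloyloxy-10β-methyloctal-5-en-7-one | C[C@]12[C@H](OC(=O)C(C)(C)C)CCCC1=CC(=O)[C@@H](O[Si](C)(C)C(C)(C)C)C2 | intermediate
8 | 8α-(tert-butyldimethylsilyloxy)-1β-pivaloyloxy-10β-methylhexalin-4,6-dien-7-yl triflate | C[C@]12[C@H](OC(=O)C(C)(C)C)CCC=C1C=C(OS(=O)(=O)C(F)(F)F)[C@@H](O[Si](C)(C)C(C)(C)C)C2 | intermediate
9 | isopropylmagnesium chloride | CC(C)[Mg]Cl | starting material
10 | 8α-(tert-butyldimethylsilyloxy)-1β-pivaloyloxy-15-noreudesma-4,6-diene | C[C@]12[C@H](OC(=O)C(C)(C)C)CCC=C1C=C(C(C)C)[C@@H](O[Si](C)(C)C(C)(C)C)C2 | intermediate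
11 | 4α-boryl-8α-(tert-butyldimethylsilyloxy)-1β-pivaloyloxy-15-noreudesm-6-ene, 5αH (monoalkylborane, not isolated) | C[C@]12[C@H](OC(=O)C(C)(C)C)CC[C@@H](B)[C@@H]1C=C(C(C)C)[C@@H](O[Si](C)(C)C(C)(C)C)C2 | intermediate
12 | 8α-(tert-butyldimethylsilyloxy)-1β-pivaloyloxy-15-noreudesm-6-en-4α-ol, 5αH | C[C@]12[C@H](OC(=O)C(C)(C)C)CC[C@@H](O)[C@@H]1C=C(C(C)C)[C@@H](O[Si](C)(C)C(C)(C)C)C2 | intermediate
13 | 8α-(tert-butyldimethylsilyloxy)-1β-pivaloyloxy-15-noreudesm-6-en-4-one, 5αH | C[C@]12[C@H](OC(=O)C(C)(C)C)CCC(=O)[C@@H]1C=C(C(C)C)[C@@H](O[Si](C)(C)C(C)(C)C)C2 | intermediate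
14 | 8α-(tert-butyldimethylsilyloxy)-1β-pivaloyloxyeudesma-4(15),6-diene, 5αH | C[C@]12[C@H](OC(=O)C(C)(C)C)CCC(=C)[C@@H]1C=C(C(C)C)[C@@H](O[Si](C)(C)C(C)(C)C)C2 | intermediate
15 | 4α-hydroperoxy-8α-(tert-butyldimethylsilyloxy)-1β-pivaloyloxyeudesm-6-ene (not isolated) | C[C@]12[C@H](OC(=O)C(C)(C)C)CC[C@@](C)(OO)[C@@H]1C=C(C(C)C)[C@@H](O[Si](C)(C)C(C)(C)C)C2 | intermediate
16 | 8α-(tert-butyldimethylsilyloxy)-1β-pivaloyloxyeudesm-6-en-4α-ol (4β-methyl) | C[C@]12[C@H](OC(=O)C(C)(C)C)CC[C@@](C)(O)[C@@H]1C=C(C(C)C)[C@@H](O[Si](C)(C)C(C)(C)C)C2 | intermediate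
17 | 8α-(tert-butyldimethylsilyloxy)eudesm-6-ene-1β,4α-diol | C[C@]12[C@H](O)CC[C@@](C)(O)[C@@H]1C=C(C(C)C)[C@@H](O[Si](C)(C)C(C)(C)C)C2 | intermediate
18 | 8α-(tert-butyldimethylsilyloxy)-4α-hydroxyeudesm-6-en-1β-yl methanesulfonate | C[C@]12[C@H](OS(C)(=O)=O)CC[C@@](C)(O)[C@@H]1C=C(C(C)C)[C@@H](O[Si](C)(C)C(C)(C)C)C2 | intermediate
19 | 6α-boryl adduct of 18 (7αH, 7β-isopropyl), drawn as the 4-O,6-C-bridged 1,2-oxaborolane (not isolated) | C[C@]12[C@H](OS(C)(=O)=O)CC[C@@]3(C)OB[C@H]([C@H]13)[C@H](C(C)C)[C@@H](O[Si](C)(C)C(C)(C)C)C2 | intermediate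
20 | sodium dihydroxyborate derived from 19 (not isolated) | [Na+].C[C@]12[C@H](OS(C)(=O)=O)CC[C@@]3(C)O[B-](O)(O)[C@H]([C@H]13)[C@H](C(C)C)[C@@H](O[Si](C)(C)C(C)(C)C)C2 | intermediate
21 | (1(10)E,5E,4R,7S,8S)-8-(tert-butyldimethylsilyloxy)germacra-1(10),5-dien-4-ol | C/C1=C\CC[C@@](C)(O)/C=C/[C@H](C(C)C)[C@@H](O[Si](C)(C)C(C)(C)C)C1 | intermediate
22 | (1(10)E,5E,4R,7S,8S)-germacra-1(10),5-diene-4,8-diol | C/C1=C\CC[C@@](C)(O)/C=C/[C@H](C(C)C)[C@@H](O)C1 | intermediate
23 | 4-acetoxybenzoyl chloride | CC(=O)Oc1ccc(C(=O)Cl)cc1 | starting material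
24 | (1(10)E,5E,4R,7S,8S)-4-hydroxygermacra-1(10),5-dien-8-yl 4-acetoxybenzoate | C/C1=C\CC[C@@](C)(O)/C=C/[C@H](C(C)C)[C@@H](OC(=O)c2ccc(OC(C)=O)cc2)C1 | intermediate
25 | (1(10)E,5E,4R,7S,8S)-4-hydroxygermacra-1(10),5-dien-8-yl 4-hydroxybenzoate, CNP0277965.1 | C/C1=C\CC[C@@](C)(O)/C=C/[C@H](C(C)C)[C@@H](OC(=O)c2ccc(O)cc2)C1 | target

Total step count: 16. Longest linear sequence: 16 steps, from 1 to 25; compounds 9 and 23 are bought.

**Steps most likely to fail**

Step 7.
- What may go wrong: once conjugation is lost, the remaining C6=C7 bond may compete for borane and be hydroborated as well. Boron may also attack C6 directly. Part of the addition may occur on the β face and give a cis ring fusion.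
- Fallback: the order of coupling and hydroboration is reversed, so that the two alkenes are told apart electronically. It sets out from 8, where C6=C7 is deactivated by the electron-withdrawing triflyloxy group. BH3·THF followed by NaBO3·4H2O should functionalise only C4=C5 and give 8α-(tert-butyldimethylsilyloxy)-4α-hydroxy-1β-pivaloyloxy-10β-methyloctal-6-en-7-yl triflate F1. Fe(acac)3-catalysed coupling of F1 with 9, using one extra equivalent to deprotonate the hydroxyl, then installs the isopropyl group. The route is rejoined at 12.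

Step 13.
- What may go wrong: borane addition to the crowded trisubstituted alkene beside the bulky silyl ether may be sluggish or poorly face-selective. Some boron may reach C7 and trigger β-elimination of the silyloxy group. The liberated diene may be hydroborated again.
- Fallback: the precursor is redesigned and the disconnection kept. Setting out from 18, Bu4NF buffered with AcOH removes the silyl group to give 4α,8α-dihydroxyeudesm-6-en-1β-yl methanesulfonate F2. The α face next to C7 is then unencumbered, and both α-oriented hydroxyls are merely tied up as alkoxyboranes on that face. The same borane, water and NaOH sequence should fragment F2 directly, and the route is rejoined at 22.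

Step 10.
- What may go wrong: the planar C4 radical may capture O2 from both faces. Hydrogen-atom transfer may reach the ring alkene. The cobalt hydride may isomerise the skipped diene into conjugation. Autoxidation may occur at the doubly allylic C5–H.
- Fallback: radical capture is replaced by a concerted, sterically demanding syn addition. Setting out from 14, OsO4 (catalytic) with N-methylmorpholine N-oxide should dihydroxylate the exocyclic methylene from the open α face. This gives 8α-(tert-butyldimethylsilyloxy)-1β-pivaloyloxyeudesm-6-ene-4α,15-diol F3. TsCl in pyridine sulfonylates only the primary hydroxyl to give the 15-tosylate F4. LiEt3BH in THF then reduces the primary sulfonate to the C15 methyl group and cleaves the pivalate in the same flask. The route is rejoined at 17.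

**Further compounds**

F1 | step 7 | 8α-(tert-butyldimethylsilyloxy)-4α-hydroxy-1β-pivaloyloxy-10β-methyloctal-6-en-7-yl triflate (5αH) | C[C@]12[C@H](OC(=O)C(C)(C)C)CC[C@@H](O)[C@@H]1C=C(OS(=O)(=O)C(F)(F)F)[C@@H](O[Si](C)(C)C(C)(C)C)C2
F2 | step 13 | 4α,8α-dihydroxyeudesm-6-en-1β-yl methanesulfonate | C[C@]12[C@H](OS(C)(=O)=O)CC[C@@](C)(O)[C@@H]1C=C(C(C)C)[C@@H](O)C2
F3 | step 10 | 8α-(tert-butyldimethylsilyloxy)-1β-pivaloyloxyeudesm-6-ene-4α,15-diol | C[C@]12[C@H](OC(=O)C(C)(C)C)CC[C@@](CO)(O)[C@@H]1C=C(C(C)C)[C@@H](O[Si](C)(C)C(C)(C)C)C2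
F4 | step 10 | 8α-(tert-butyldimethylsilyloxy)-4α-hydroxy-1β-pivaloyloxyeudesm-6-en-15-yl 4-methylbenzenesulfonate | C[C@]12[C@H](OC(=O)C(C)(C)C)CC[C@@](COS(=O)(=O)c3ccc(C)cc3)(O)[C@@H]1C=C(C(C)C)[C@@H](O[Si](C)(C)C(C)(C)C)C2
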